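**Strategy.** The flavone is cut through ring A: C5–C6, C7–C8 and C4a–C5 are formed late, so rings B and C are first assembled as a 6-aryl-4-pyranone carrying a diazoacetyl group on the carbon that becomes C8a. The key step exploits the meta relation of the C5 and C7 oxygens on a ring fused to the pyranone at C4a–C8a. A photochemically generated pyranonyl ketene (future C5 and C8) and a silyloxyacetylene (future C6 and C7) merge by cycloaddition, ring opening and electrocyclisation. This delivers ring A with a free 5-OH and a silyl-masked 7-OH, both distinct from the four methyl ethers. Fluoride then unmasks the target.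

Key step: step 6

Remark: flavone numbering (O1, C2–C4, C4a, C5–C8, C8a; primed numbers for ring B) is used for 17 and 18. β-Dicarbonyl compounds are drawn as keto forms although largely enolised. Diazomethane is used as a pre-made ethereal solution. The target has no stereocentre.

**Route**

Step 1
Reactants: 1 1,2,3,4-tetramethoxybenzene
Product: 2 1-(2,3,4,5-tetramethoxyphenyl)ethan-1-one
Conditions: Ac2O (1.5 equiv), Sc(OTf)3 (10 mol%), MeNO2, 50 °C
Reagents that add atoms: acetic anhydride, CC(=O)OC(C)=O
Why: Friedel–Crafts acetylation should occur at either of the two equivalent free positions of 1 (each ortho and para to a methoxy group), and a catalytic Lewis acid with the anhydride avoids the ortho-demethylation that stoichiometric AlCl3 tends to cause.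

Step 2
Reactants: 2 1-(2,3,4,5-tetramethoxyphenyl)ethan-1-one
Product: 3 1-(2,3,4,5-tetramethoxyphenyl)butane-1,3-dione
Conditions: NaH (2.5 equiv), EtOAc (5 equiv), THF, reflux; then aq. HCl
Reagents that add atoms: ethyl acetate, CCOC(C)=O
Why: In this crossed Claisen condensation the sodium enolate of the aryl methyl ketone is acylated by ethyl acetate, and deprotonation of the β-diketone formed pulls the equilibrium forward until acidification releases 3.

Step 3
Reactants: 3 1-(2,3,4,5-tetramethoxyphenyl)butane-1,3-dione; 4 diethyl oxalate
Product: 7 4-oxo-6-(2,3,4,5-tetramethoxyphenyl)-4H-pyran-2-carboxylic acid, via triketo ester 5 (not isolated), via ethyl pyranone-2-carboxylate 6 (not isolated)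
Conditions: NaOEt (3 equiv), EtOH, 0 °C to reflux; then conc. HCl, AcOH, 100 °C
Reagents that add atoms: water, O
Why: Claisen condensation of the non-enolisable oxalate at the terminal methyl group of the β-diketone (the same event as the second acylation in the classical chelidonic acid synthesis) should give the 1,3,5-triketone, which in hot aqueous acid cyclodehydrates to the 4-pyranone and loses its ethyl ester by hydrolysis while the aryl methyl ethers are inert to HCl.

Step 4
Reactants: 7 4-oxo-6-(2,3,4,5-tetramethoxyphenyl)-4H-pyran-2-carboxylic acid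
Product: 9 2-(2-diazoacetyl)-6-(2,3,4,5-tetramethoxyphenyl)-4H-pyran-4-one, via pyranone-2-carbonyl chloride 8 (not isolated)
Conditions: (COCl)2, DMF (cat.), CH2Cl2, 0 °C to rt, evaporate; then CH2N2 (3 equiv), Et2O–THF, 0 °C, dark
Reagents that add atoms: diazomethane, C=[N+]=[N-]
Why: In this Arndt–Eistert-type acylation the acyl chloride, which has no α-hydrogen, acylates diazomethane at carbon while a second equivalent removes the HCl, and at 0 °C this should be much faster than dipolar cycloaddition to the vinylogous-ester double bonds of the pyranone.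

Step 5
Reactants: 10 ethyl dibromoacetate; 11 chlorotriisopropylsilane
Product: 13 (ethynyloxy)triisopropylsilane, via lithium ethynolate 12 (not isolated)
Conditions: t-BuLi (4 equiv), THF, −78 °C to 0 °C; then 11 (1.1 equiv), −78 °C to rt
Reagents that add atoms: none
Why: Twofold bromine–lithium exchange on the α,α-dibromo ester and cleavage of the resulting ester dianion with loss of lithium ethoxide should give the ynolate (half of the t-BuLi destroys the tert-butyl bromide formed), and the bulky chlorosilane silylates it at oxygen in preference to carbon.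

Step 6
Reactants: 9 2-(2-diazoacetyl)-6-(2,3,4,5-tetramethoxyphenyl)-4H-pyran-4-one; 13 (ethynyloxy)triisopropylsilane
Product: 17 5-hydroxy-2',3',4',5'-tetramethoxy-7-(triisopropylsilyloxy)flavone, via pyranonylketene 14 (not isolated), via silyloxycyclobutenone 15 (not isolated), via dienylketene 16 (not isolated)
Conditions: 13 (2 equiv), degassed ClCH2CH2Cl, hν (365 nm LED, Pyrex), 25 °C; then 80 °C
Reagents that add atoms: none
Why: Light expels N2 from 9 and the Wolff 1,2-shift places the pyranonyl group on the former diazo carbon, giving ketene 14, whose C=C is conjugated with the pyranone C2=C3 bond; [2+2] cycloaddition with 13 gives cyclobutenone 15, which on warming undergoes 4π-electrocyclic opening to dienylketene 16, 6π-electrocyclisation and a proton shift to the phenol. The closest known reaction is the Danheiser benzannulation in its photo-Wolff form, established for alkenyl, aryl and heteroaryl diazomethyl ketones with silyloxyalkynes, of which the pyranonyl ketone is a new member. Ring A is the only ring closed, by thermal disrotatory 6π-electrocyclisation that joins the ketene carbon (C5) to pyranone C3 (C4a), after the cycloaddition has made C5–C6 and C7–C8. No stereocentre is formed, and the stereocentre of 15 is erased on ring opening. The selectivity required is the orientation of the cycloaddition, which the polarised ynol ether secures: its nucleophilic unsubstituted carbon bonds to the electrophilic ketene carbonyl carbon, so the silyloxy carbon becomes C7, meta to the C5 hydroxyl, while closure can only reach C3 because the ketene hangs from C2 of the pyranone. Irradiation at 365 nm addresses the diazo ketone chromophore while sparing the 4-pyranone, whose own photochemistry needs shorter wavelengths, and the hydrogen-bonded 5-OH is a poor trap for residual ketene.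

Step 7
Reactants: 17 5-hydroxy-2',3',4',5'-tetramethoxy-7-(triisopropylsilyloxy)flavone
Product: 18 5,7-dihydroxy-2',3',4',5'-tetramethoxyflavone
Conditions: Bu4NF (1.1 equiv), AcOH (1.1 equiv), THF, 0 °C
Reagents that add atoms: none
Why: Fluoride-induced desilylation of the aryl silyl ether is driven by the strong Si–F bond and the good 7-phenoxide leaving group, and the acetic acid buffer protects the pyranone ring from base while the methyl ethers and the chelated 5-OH are untouched.

**Compound list**

1 | 1,2,3,4-tetramethoxybenzene | COc1ccc(OC)c(OC)c1OC | starting material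
2 | 1-(2,3,4,5-tetramethoxyphenyl)ethan-1-one | CC(=O)c1cc(OC)c(OC)c(OC)c1OC | intermediate
3 | 1-(2,3,4,5-tetramethoxyphenyl)butane-1,3-dione | CC(=O)CC(=O)c1cc(OC)c(OC)c(OC)c1OC | intermediate
4 | diethyl oxalate | CCOC(=O)C(=O)OCC | starting material
5 | ethyl 2,4,6-trioxo-6-(2,3,4,5-tetramethoxyphenyl)hexanoate (formed as its sodium enolate) | CCOC(=O)C(=O)CC(=O)CC(=O)c1cc(OC)c(OC)c(OC)c1OC | intermediate
6 | ethyl 4-oxo-6-(2,3,4,5-tetramethoxyphenyl)-4H-pyran-2-carboxylate | CCOC(=O)c1cc(=O)cc(-c2cc(OC)c(OC)c(OC)c2OC)o1 | intermediate
7 | 4-oxo-6-(2,3,4,5-tetramethoxyphenyl)-4H-pyran-2-carboxylic acid | OC(=O)c1cc(=O)cc(-c2cc(OC)c(OC)c(OC)c2OC)o1 | intermediate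
8 | 4-oxo-6-(2,3,4,5-tetramethoxyphenyl)-4H-pyran-2-carbonyl chloride | ClC(=O)c1cc(=O)cc(-c2cc(OC)c(OC)c(OC)c2OC)o1 | intermediate
9 | 2-(2-diazoacetyl)-6-(2,3,4,5-tetramethoxyphenyl)-4H-pyran-4-one | [N-]=[N+]=CC(=O)c1cc(=O)cc(-c2cc(OC)c(OC)c(OC)c2OC)o1 | intermediate
10 | ethyl dibromoacetate | CCOC(=O)C(Br)Br | starting material
11 | chlorotriisopropylsilane | CC(C)[Si](Cl)(C(C)C)C(C)C | starting material
12 | lithium ethynolate (HC≡COLi) | [Li+].[O-]C#C | intermediate
13 | (ethynyloxy)triisopropylsilane | C#CO[Si](C(C)C)(C(C)C)C(C)C | intermediate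
14 | 2-[4-oxo-6-(2,3,4,5-tetramethoxyphenyl)-4H-pyran-2-yl]ethen-1-one (pyranonylketene) | O=C=Cc1cc(=O)cc(-c2cc(OC)c(OC)c(OC)c2OC)o1 | intermediate
15 | 4-[4-oxo-6-(2,3,4,5-tetramethoxyphenyl)-4H-pyran-2-yl]-3-(triisopropylsilyloxy)cyclobut-2-en-1-one (racemic) | O=C1C=C(O[Si](C(C)C)(C(C)C)C(C)C)C1c1cc(=O)cc(-c2cc(OC)c(OC)c(OC)c2OC)o1 | intermediate
16 | (3E)-4-[4-oxo-6-(2,3,4,5-tetramethoxyphenyl)-4H-pyran-2-yl]-3-(triisopropylsilyloxy)buta-1,3-dien-1-one (pyranonyl group cis to the ketene carbon) | O=C=C/C(O[Si](C(C)C)(C(C)C)C(C)C)=C\c1cc(=O)cc(-c2cc(OC)c(OC)c(OC)c2OC)o1 | intermediate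
17 | 5-hydroxy-2',3',4',5'-tetramethoxy-7-(triisopropylsilyloxy)flavone | COc1cc(-c2cc(=O)c3c(O)cc(O[Si](C(C)C)(C(C)C)C(C)C)cc3o2)c(OC)c(OC)c1OC | intermediate
18 | 5,7-dihydroxy-2',3',4',5'-tetramethoxyflavone | COc1cc(-c2cc(=O)c3c(O)cc(O)cc3o2)c(OC)c(OC)c1OC | target

**Step count and risk**

Total step count: 7. Longest linear sequence: 6 steps (steps 1, 2, 3, 4, 6, 7); step 5 is a one-step side branch.

Steps most likely to fail:

1. Step 6. The photolysis may divert into photoisomerisation of the pyranone ring. The ketene may be lost by dimerisation or by acylating the product phenol before it meets the alkyne. The cascade may also stall before closure onto the electron-poor pyranone C3. The fallback brings ring A in intact by established chemistry and sets out from acetophenone 2. Claisen condensation of 2 with diethyl carbonate (NaH, toluene, reflux) should give ethyl 3-oxo-3-(2,3,4,5-tetramethoxyphenyl)propanoate F1. Solvent-free thermal condensation of F1 with phloroglucinol at about 240 °C (phenol–β-keto ester chromone synthesis of the Mentzer type) should then give the 5,7-dihydroxyflavone directly, coming back to the route at target 18.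

2. Step 5. Proton abstraction at the α-carbon may compete with bromine–lithium exchange, and the ynolate may be silylated at carbon, giving the silylketene, instead of at oxygen. The volatile product may also be lost on isolation. The fallback changes the ynolate source and sets out from chlorosilane 11. Commercial 3-phenylisoxazole is lithiated at C5 (n-BuLi, THF, −78 °C) to 5-lithio-3-phenylisoxazole F2. On warming, F2 should fragment by cycloreversion into benzonitrile and lithium ethynolate 12, free of ethoxide and of excess alkyllithium. Silylation with 11 comes back to the route at 13.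

3. Step 4. Diazomethane may add as a dipole across the electron-poor pyranone double bond, and the chlorinating agent may attack the pyranone carbonyl. The fallback avoids both the acid chloride and diazomethane and sets out from acid 7. Activation with 1,1'-carbonyldiimidazole and C-acylation of the magnesium enolate of KO2CCH2CO2Et (MgCl2, Et3N, THF) should give ethyl 3-oxo-3-[4-oxo-6-(2,3,4,5-tetramethoxyphenyl)-4H-pyran-2-yl]propanoate F3. Hydrolysis and decarboxylation in hot aqueous H2SO4/AcOH should give 2-acetyl-6-(2,3,4,5-tetramethoxyphenyl)-4H-pyran-4-one F4. Detrifluoroacetylative diazo transfer then follows: LiN(SiMe3)2 and CF3CO2CH2CF3 (THF, −78 °C) give 4,4,4-trifluoro-1-[4-oxo-6-(2,3,4,5-tetramethoxyphenyl)-4H-pyran-2-yl]butane-1,3-dione F5, which is not isolated, and MsN3, Et3N and H2O in MeCN transfer the diazo group, coming back to the route at 9.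

**Further compounds**

F1 | step 6 | ethyl 3-oxo-3-(2,3,4,5-tetramethoxyphenyl)propanoate | CCOC(=O)CC(=O)c1cc(OC)c(OC)c(OC)c1OC
F2 | step 5 | 5-lithio-3-phenylisoxazole | [Li]c1cc(-c2ccccc2)no1
F3 | step 4 | ethyl 3-oxo-3-[4-oxo-6-(2,3,4,5-tetramethoxyphenyl)-4H-pyran-2-yl]propanoate | CCOC(=O)CC(=O)c1cc(=O)cc(-c2cc(OC)c(OC)c(OC)c2OC)o1
F4 | step 4 | 2-acetyl-6-(2,3,4,5-tetramethoxyphenyl)-4H-pyran-4-one | CC(=O)c1cc(=O)cc(-c2cc(OC)c(OC)c(OC)c2OC)o1
F5 | step 4 | 4,4,4-trifluoro-1-[4-oxo-6-(2,3,4,5-tetramethoxyphenyl)-4H-pyran-2-yl]butane-1,3-dione | O=C(CC(=O)C(F)(F)F)c1cc(=O)cc(-c2cc(OC)c(OC)c(OC)c2OC)o1
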